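The carbocycle (C4a, C5, C6, C7, C8, C8a) is disconnected at C4a–C5 and C8–C8a. It is closed by an endo Diels–Alder reaction between an enantiopure N-Boc-3-benzyloxy-2-methyl-2,3-dihydro-4-pyridone (ring A; C2/C3 from a Sharpless aminohydroxylation; C4 carbonyl as removable activator) and an (E)-1-alkylbuta-1,3-diene carrying the C5' carbinol. In one operation the step joins both halves, closes ring B and sets C4a, C5 and C8a. It exploits the all-cis H-4a/H-5/H-8a array of the cis-fused ring B and its anti relation to the pseudoaxial C2 methyl. Deoxygenation at C4, hydrogenation, acylation and acidolysis complete the synthesis.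

Key step: step 11

Remark: pent-4-en-1-ylmagnesium bromide is taken as the commercial THF solution; the C4 carbinol made in step 12 is carried as an epimer mixture (C4 becomes CH2 in step 14), so the SMILES of 15 and 16 leave C4 undefined.

Step 1
Reactants: 1 ethyl (E)-but-2-enoate
Product: 2 ethyl (2S,3R)-3-[(tert-butoxycarbonyl)amino]-2-hydroxybutanoate
Conditions: BocNH2, NaOH, t-BuOCl, K2OsO2(OH)4 (4 mol%), (DHQD)2PHAL (5 mol%), n-PrOH/H2O 1:1, 0 °C
Reagents that add atoms: tert-butyl carbamate, NC(=O)OC(C)(C)C; water, O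
Why: Sharpless asymmetric aminohydroxylation should add N and O syn across the E-alkene with nitrogen at the β-carbon, the (DHQD)2PHAL ligand selecting the face that gives the (2S,3R) syn amino alcohol (the future C3 and C2, cis on ring A).

Step 2
Reactants: 2 ethyl (2S,3R)-3-[(tert-butoxycarbonyl)amino]-2-hydroxybutanoate
Product: 3 ethyl (2S,3R)-2-(benzyloxy)-3-[(tert-butoxycarbonyl)amino]butanoate
Conditions: BnBr, Ag2O, CH2Cl2, rt, dark
Reagents that add atoms: benzyl bromide, BrCc1ccccc1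
Why: Silver-oxide-mediated Williamson etherification should benzylate the hydroxyl under non-basic conditions, leaving the NHBoc group and the α-stereocentre untouched.

Step 3
Reactants: 3 ethyl (2S,3R)-2-(benzyloxy)-3-[(tert-butoxycarbonyl)amino]butanoate
Product: 4 tert-butyl N-[(2R,3S)-3-(benzyloxy)-4-[methoxy(methyl)amino]-4-oxobutan-2-yl]carbamate
Conditions: MeNH(OMe)·HCl, i-PrMgCl, THF, −20 °C to 0 °C
Reagents that add atoms: N,O-dimethylhydroxylamine hydrochloride, CNOC.Cl
Why: Aminolysis of the ester by the magnesium amide of N,O-dimethylhydroxylamine should give the Weinreb amide, the low temperature protecting the α-alkoxy centre from enolisation.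

Step 4
Reactants: 4 tert-butyl N-[(2R,3S)-3-(benzyloxy)-4-[methoxy(methyl)amino]-4-oxobutan-2-yl]carbamate
Product: 5 tert-butyl N-[(2R,3S)-3-(benzyloxy)-4-oxohex-5-yn-2-yl]carbamate
Conditions: ethynylmagnesium bromide (excess), THF, 0 °C; cold aq. NaHSO4 quench
Reagents that add atoms: ethynylmagnesium bromide, C#C[Mg]Br
Why: Weinreb ketone synthesis: the chelated tetrahedral adduct should persist until work-up, so only one ethynyl group is delivered and the ynone results.

Step 5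
Reactants: 5 tert-butyl N-[(2R,3S)-3-(benzyloxy)-4-oxohex-5-yn-2-yl]carbamate
Product: 7 (2R,3S)-3-(benzyloxy)-2-methyl-2,3-dihydropyridin-4(1H)-one, via β-chlorovinyl ketone hydrochloride 6 (not isolated)
Conditions: 4 M HCl in 1,4-dioxane, rt; concentrate; K2CO3, MeOH, rt
Reagents that add atoms: none
Why: Acidolysis of the Boc group with HCl addition to the ynone gives the β-chlorovinyl ketone; on neutralisation the free amine should close ring A by 6-endo addition–elimination (intramolecular aza-Michael reaction) to the vinylogous amide without touching C2 or C3.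

Step 6
Reactants: 7 (2R,3S)-3-(benzyloxy)-2-methyl-2,3-dihydropyridin-4(1H)-one
Product: 8 tert-butyl (2R,3S)-3-(benzyloxy)-2-methyl-4-oxo-3,4-dihydropyridine-1(2H)-carboxylate
Conditions: Boc2O, DMAP (cat.), Et3N, MeCN, rt
Reagents that add atoms: di-tert-butyl dicarbonate, CC(C)(C)OC(=O)OC(=O)OC(C)(C)C
Why: DMAP-catalysed N-acylation of the vinylogous amide N–H installs the carbamate that activates the enone as a dienophile and, through A(1,3) strain, forces the C2 methyl pseudoaxial.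

Step 7
Reactants: 9 (R)-2-propyloxirane
Product: 10 (R)-dec-9-en-4-ol
Conditions: pent-4-en-1-ylmagnesium bromide, CuI (10 mol%), THF, −30 °C to 0 °C
Reagents that add atoms: pent-4-en-1-ylmagnesium bromide, C=CCCC[Mg]Br
Why: Copper-catalysed SN2 opening of the terminal epoxide at its CH2 carbon leaves the carbinol centre (the future C5', R) untouched.

Step 8
Reactants: 10 (R)-dec-9-en-4-ol
Product: 11 tert-butyl{[(4R)-dec-9-en-4-yl]oxy}dimethylsilane
Conditions: TBSCl, imidazole, DMF, rt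
Reagents that add atoms: tert-butyldimethylsilyl chloride, CC(C)(C)[Si](C)(C)Cl
Why: Imidazole-promoted silylation of the secondary alcohol is routine and masks O5' until the last step.

Step 9
Reactants: 11 tert-butyl{[(4R)-dec-9-en-4-yl]oxy}dimethylsilane
Product: 12 (2E,8R)-8-[(tert-butyldimethylsilyl)oxy]undec-2-enal
Conditions: (E)-but-2-enal (5 equiv), second-generation Grubbs catalyst RuCl2(=CHPh)(PCy3)(H2IMes) (3 mol%), CH2Cl2, 40 °C
Reagents that add atoms: (E)-but-2-enal, C/C=C/C=O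
Why: Olefin cross-metathesis of a terminal alkene with an enal should be selective for the cross product and give the thermodynamically favoured E-enal.

Step 10
Reactants: 12 (2E,8R)-8-[(tert-butyldimethylsilyl)oxy]undec-2-enal
Product: 13 tert-butyl{[(4R,9E)-dodeca-9,11-dien-4-yl]oxy}dimethylsilane
Conditions: Ph3PCH3Br, KN(SiMe3)2, THF, −78 °C to 0 °C
Reagents that add atoms: methyltriphenylphosphonium bromide, C[P+](c1ccccc1)(c1ccccc1)c1ccccc1.[Br-]
Why: Wittig methylenation of the enal with the non-stabilised ylide should give the terminal diene with the E-alkene retained.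

Step 11
Reactants: 8 tert-butyl (2R,3S)-3-(benzyloxy)-2-methyl-4-oxo-3,4-dihydropyridine-1(2H)-carboxylate; 13 tert-butyl{[(4R,9E)-dodeca-9,11-dien-4-yl]oxy}dimethylsilane
Product: 14 tert-butyl (2R,3S,4aS,5S,8aR)-3-(benzyloxy)-5-[(5R)-5-[(tert-butyldimethylsilyl)oxy]octyl]-2-methyl-4-oxo-3,4,4a,5,8,8a-hexahydroquinoline-1(2H)-carboxylate
Conditions: Me2AlCl (2.0 equiv), 13 (1.5 equiv), CH2Cl2, −78 °C to −20 °C
Reagents that add atoms: none
Why: Concerted, asynchronous [4+2] cycloaddition in which Me2AlCl chelates the C4 carbonyl and the C3 benzyloxy oxygen and so lowers the LUMO of the C4a=C8a bond; the closest known reaction type is the Lewis-acid-promoted Diels–Alder reaction of cyclic enones and N-acyl vinylogous amides with 1-alkyl dienes. Ring B is closed by intermolecular suprafacial addition across C4a=C8a, forming C8–C8a (to the β-carbon, larger LUMO coefficient) and C4a–C5 ("ortho" orientation), so the alkyl chain lands on C5. The cis ring fusion at C4a/C8a follows from the cis geometry of the ring alkene, and its absolute sense from approach of the diene anti to the pseudoaxial C2 methyl (A(1,3) strain with the N-Boc group), as cycloadditions to N-acyl-2-alkyl-1,2-dihydropyridines proceed. C5 is set by the endo transition state (diene over ring A and its carbonyl), which with the E-alkene places H-5 cis to H-4a. The step needs ortho regioselectivity, endo selectivity and π-facial selectivity; these are secured by the polarised dienophile, the chelating Lewis acid and the axial-methyl/equatorial-benzyloxy arrangement, while the remote C5' centre has no influence.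

Step 12
Reactants: 14 tert-butyl (2R,3S,4aS,5S,8aR)-3-(benzyloxy)-5-[(5R)-5-[(tert-butyldimethylsilyl)oxy]octyl]-2-methyl-4-oxo-3,4,4a,5,8,8a-hexahydroquinoline-1(2H)-carboxylate
Product: 15 tert-butyl (2R,3S,4aS,5S,8aR)-3-(benzyloxy)-5-[(5R)-5-[(tert-butyldimethylsilyl)oxy]octyl]-4-hydroxy-2-methyl-3,4,4a,5,8,8a-hexahydroquinoline-1(2H)-carboxylate (C4 epimers)
Conditions: NaBH4, CeCl3·7H2O, MeOH, −40 °C to 0 °C
Reagents that add atoms: none
Why: Luche-type 1,2-reduction at low temperature should reduce the ketone without enolising C3 or C4a; the new C4 centre is erased later.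

Step 13
Reactants: 15 tert-butyl (2R,3S,4aS,5S,8aR)-3-(benzyloxy)-5-[(5R)-5-[(tert-butyldimethylsilyl)oxy]octyl]-4-hydroxy-2-methyl-3,4,4a,5,8,8a-hexahydroquinoline-1(2H)-carboxylate (C4 epimers)
Product: 16 tert-butyl (2R,3S,4aS,5S,8aR)-3-(benzyloxy)-5-[(5R)-5-[(tert-butyldimethylsilyl)oxy]octyl]-4-[(1H-imidazol-1-ylcarbonothioyl)oxy]-2-methyl-3,4,4a,5,8,8a-hexahydroquinoline-1(2H)-carboxylate (C4 epimers)
Conditions: 1,1'-thiocarbonyldiimidazole, DMAP (cat.), ClCH2CH2Cl, 70 °C
Reagents that add atoms: 1,1'-thiocarbonyldiimidazole, S=C(n1ccnc1)n1ccnc1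
Why: Thioacylation of the secondary alcohol under neutral conditions (first half of a Barton–McCombie deoxygenation) avoids alkoxide chemistry next to the N-Boc group.

Step 14
Reactants: 16 tert-butyl (2R,3S,4aS,5S,8aR)-3-(benzyloxy)-5-[(5R)-5-[(tert-butyldimethylsilyl)oxy]octyl]-4-[(1H-imidazol-1-ylcarbonothioyl)oxy]-2-methyl-3,4,4a,5,8,8a-hexahydroquinoline-1(2H)-carboxylate (C4 epimers)
Product: 17 tert-butyl (2R,3R,4aS,5S,8aR)-3-(benzyloxy)-5-[(5R)-5-[(tert-butyldimethylsilyl)oxy]octyl]-2-methyl-3,4,4a,5,8,8a-hexahydroquinoline-1(2H)-carboxylate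
Conditions: Bu3SnH, AIBN (cat.), toluene, 100 °C
Reagents that add atoms: none
Why: Barton–McCombie radical deoxygenation (stannyl radical addition to C=S, β-scission to the C4 radical, hydrogen transfer) should turn C4 into CH2 and so erase the activating oxygen without touching C3 or C4a.

Step 15
Reactants: 17 tert-butyl (2R,3R,4aS,5S,8aR)-3-(benzyloxy)-5-[(5R)-5-[(tert-butyldimethylsilyl)oxy]octyl]-2-methyl-3,4,4a,5,8,8a-hexahydroquinoline-1(2H)-carboxylate
Product: 18 tert-butyl (2R,3R,4aS,5S,8aR)-5-[(5R)-5-[(tert-butyldimethylsilyl)oxy]octyl]-3-hydroxy-2-methyloctahydroquinoline-1(2H)-carboxylate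
Conditions: H2 (1 atm), 10% Pd/C, EtOAc, rt
Reagents that add atoms: none
Why: Heterogeneous hydrogenation should saturate the C6=C7 alkene and hydrogenolyse the benzyl ether in one operation; no stereocentre is created and the Boc and TBS groups are stable.

Step 16
Reactants: 19 (E)-hex-2-enal
Product: 20 (2E,4E)-octa-2,4-dienoic acid
Conditions: malonic acid, pyridine, piperidine (cat.), 90 °C
Reagents that add atoms: malonic acid, OC(=O)CC(=O)O
Why: Knoevenagel–Doebner condensation with decarboxylation should give the thermodynamically favoured 2E alkene while the 4E geometry of the enal is retained.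

Step 17
Reactants: 18 tert-butyl (2R,3R,4aS,5S,8aR)-5-[(5R)-5-[(tert-butyldimethylsilyl)oxy]octyl]-3-hydroxy-2-methyloctahydroquinoline-1(2H)-carboxylate; 20 (2E,4E)-octa-2,4-dienoic acid
Product: 21 (2R,3R,4aS,5S,8aR)-1-(tert-butoxycarbonyl)-5-[(5R)-5-[(tert-butyldimethylsilyl)oxy]octyl]-2-methyldecahydroquinolin-3-yl (2E,4E)-octa-2,4-dienoate
Conditions: EDC·HCl, DMAP, CH2Cl2, rt
Reagents that add atoms: none
Why: Steglich (carbodiimide/DMAP) esterification acylates the only free hydroxyl (C3) with retention, nitrogen being masked as Boc and O5' as the TBS ether.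

Step 18
Reactants: 21 (2R,3R,4aS,5S,8aR)-1-(tert-butoxycarbonyl)-5-[(5R)-5-[(tert-butyldimethylsilyl)oxy]octyl]-2-methyldecahydroquinolin-3-yl (2E,4E)-octa-2,4-dienoate
Product: 22 (2R,3R,4aS,5S,8aR)-5-[(5R)-5-hydroxyoctyl]-2-methyldecahydroquinolin-3-yl (2E,4E)-octa-2,4-dienoate (CNP0186076.5)
Conditions: TFA/H2O 9:1, 0 °C to rt; aq. NaHCO3 work-up
Reagents that add atoms: none
Why: Aqueous acidolysis should remove the Boc group (as 2-methylpropene and CO2) and hydrolyse the TBS ether in one operation, the dienoate ester being stable to these conditions.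

Compound list
1 | ethyl (E)-but-2-enoate | CCOC(=O)/C=C/C | starting material
2 | ethyl (2S,3R)-3-[(tert-butoxycarbonyl)amino]-2-hydroxybutanoate | CCOC(=O)[C@@H](O)[C@@H](C)NC(=O)OC(C)(C)C | intermediate
3 | ethyl (2S,3R)-2-(benzyloxy)-3-[(tert-butoxycarbonyl)amino]butanoate | CCOC(=O)[C@@H](OCc1ccccc1)[C@@H](C)NC(=O)OC(C)(C)C | intermediate
4 | tert-butyl N-[(2R,3S)-3-(benzyloxy)-4-[methoxy(methyl)amino]-4-oxobutan-2-yl]carbamate | CON(C)C(=O)[C@@H](OCc1ccccc1)[C@@H](C)NC(=O)OC(C)(C)C | intermediate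
5 | tert-butyl N-[(2R,3S)-3-(benzyloxy)-4-oxohex-5-yn-2-yl]carbamate | C#CC(=O)[C@@H](OCc1ccccc1)[C@@H](C)NC(=O)OC(C)(C)C | intermediate
6 | (1Z,4S,5R)-5-amino-4-(benzyloxy)-1-chlorohex-1-en-3-one hydrochloride (β-chlorovinyl ketone hydrochloride, not isolated) | Cl/C=C\C(=O)[C@@H](OCc1ccccc1)[C@@H](C)N.Cl | intermediate
7 | (2R,3S)-3-(benzyloxy)-2-methyl-2,3-dihydropyridin-4(1H)-one | c1ccccc1CO[C@@H]1C(=O)C=CN[C@@H]1C | intermediate
8 | tert-butyl (2R,3S)-3-(benzyloxy)-2-methyl-4-oxo-3,4-dihydropyridine-1(2H)-carboxylate | c1ccccc1CO[C@@H]1C(=O)C=CN(C(=O)OC(C)(C)C)[C@@H]1C | intermediate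
9 | (R)-2-propyloxirane | CCC[C@@H]1CO1 | starting material
10 | (R)-dec-9-en-4-ol | CCC[C@@H](O)CCCCC=C | intermediate
11 | tert-butyl{[(4R)-dec-9-en-4-yl]oxy}dimethylsilane | CCC[C@@H](O[Si](C)(C)C(C)(C)C)CCCCC=C | intermediate
12 | (2E,8R)-8-[(tert-butyldimethylsilyl)oxy]undec-2-enal | CCC[C@@H](O[Si](C)(C)C(C)(C)C)CCCC/C=C/C=O | intermediate
13 | tert-butyl{[(4R,9E)-dodeca-9,11-dien-4-yl]oxy}dimethylsilane | CCC[C@@H](O[Si](C)(C)C(C)(C)C)CCCC/C=C/C=C | intermediate
14 | tert-butyl (2R,3S,4aS,5S,8aR)-3-(benzyloxy)-5-[(5R)-5-[(tert-butyldimethylsilyl)oxy]octyl]-2-methyl-4-oxo-3,4,4a,5,8,8a-hexahydroquinoline-1(2H)-carboxylate (cis-fused; H-4a, H-5, H-8a mutually cis, on the face of the C2 methyl) | c1ccccc1CO[C@@H]1C(=O)[C@H]2[C@@H](CCCC[C@H](O[Si](C)(C)C(C)(C)C)CCC)C=CC[C@H]2N(C(=O)OC(C)(C)C)[C@@H]1C | intermediate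
15 | tert-butyl (2R,3S,4aS,5S,8aR)-3-(benzyloxy)-5-[(5R)-5-[(tert-butyldimethylsilyl)oxy]octyl]-4-hydroxy-2-methyl-3,4,4a,5,8,8a-hexahydroquinoline-1(2H)-carboxylate (C4 epimers) | c1ccccc1CO[C@@H]1C(O)[C@H]2[C@@H](CCCC[C@H](O[Si](C)(C)C(C)(C)C)CCC)C=CC[C@H]2N(C(=O)OC(C)(C)C)[C@@H]1C | intermediate
16 | tert-butyl (2R,3S,4aS,5S,8aR)-3-(benzyloxy)-5-[(5R)-5-[(tert-butyldimethylsilyl)oxy]octyl]-4-[(1H-imidazol-1-ylcarbonothioyl)oxy]-2-methyl-3,4,4a,5,8,8a-hexahydroquinoline-1(2H)-carboxylate (C4 epimers) | c1ccccc1CO[C@@H]1C(OC(=S)n3ccnc3)[C@H]2[C@@H](CCCC[C@H](O[Si](C)(C)C(C)(C)C)CCC)C=CC[C@H]2N(C(=O)OC(C)(C)C)[C@@H]1C | intermediate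
17 | tert-butyl (2R,3R,4aS,5S,8aR)-3-(benzyloxy)-5-[(5R)-5-[(tert-butyldimethylsilyl)oxy]octyl]-2-methyl-3,4,4a,5,8,8a-hexahydroquinoline-1(2H)-carboxylate | c1ccccc1CO[C@@H]1C[C@H]2[C@@H](CCCC[C@H](O[Si](C)(C)C(C)(C)C)CCC)C=CC[C@H]2N(C(=O)OC(C)(C)C)[C@@H]1C | intermediate
18 | tert-butyl (2R,3R,4aS,5S,8aR)-5-[(5R)-5-[(tert-butyldimethylsilyl)oxy]octyl]-3-hydroxy-2-methyloctahydroquinoline-1(2H)-carboxylate | O[C@@H]1C[C@H]2[C@@H](CCCC[C@H](O[Si](C)(C)C(C)(C)C)CCC)CCC[C@H]2N(C(=O)OC(C)(C)C)[C@@H]1C | intermediate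
19 | (E)-hex-2-enal | CCC/C=C/C=O | starting material
20 | (2E,4E)-octa-2,4-dienoic acid | CCC/C=C/C=C/C(=O)O | intermediate
21 | (2R,3R,4aS,5S,8aR)-1-(tert-butoxycarbonyl)-5-[(5R)-5-[(tert-butyldimethylsilyl)oxy]octyl]-2-methyldecahydroquinolin-3-yl (2E,4E)-octa-2,4-dienoate | CCC/C=C/C=C/C(=O)O[C@@H]1C[C@H]2[C@@H](CCCC[C@H](O[Si](C)(C)C(C)(C)C)CCC)CCC[C@H]2N(C(=O)OC(C)(C)C)[C@@H]1C | intermediate
22 | (2R,3R,4aS,5S,8aR)-5-[(5R)-5-hydroxyoctyl]-2-methyldecahydroquinolin-3-yl (2E,4E)-octa-2,4-dienoate (CNP0186076.5) | CCC/C=C/C=C/C(=O)O[C@@H]1C[C@H]2[C@@H](CCCC[C@H](O)CCC)CCC[C@H]2N[C@@H]1C | target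

Total step count: 18. Longest linear sequence: 13 steps (steps 1–6, 11–15, 17, 18).

Steps most likely to fail

Step 11 (key step). The N-Boc vinylogous imide may be too weak a dienophile for an unactivated 1-alkyl diene. Lewis-acid-induced diene oligomerisation or carbamate cleavage could then outrun cycloaddition, and a stepwise Michael-type pathway (axial attack at C8a syn to the methyl) could erode the π-facial selectivity. The fallback is a thermal, Lewis-acid-free cycloaddition with a more nucleophilic 2-silyloxydiene, paid for by a second deoxygenation; it sets out from 11 and 8 and returns at 18. Cross-metathesis of 11 with but-3-en-2-one (second-generation Grubbs catalyst, CH2Cl2, 40 °C) should give (3E,9R)-9-[(tert-butyldimethylsilyl)oxy]dodec-3-en-2-one F1. Soft enolisation (Et3SiOTf, Et3N, CH2Cl2, 0 °C) should give the cross-conjugated diene triethyl{[(3E,9R)-9-[(tert-butyldimethylsilyl)oxy]dodeca-1,3-dien-2-yl]oxy}silane F2. Heating F2 with 8 (toluene, 110 °C) should give, by the same ortho/endo/anti-to-methyl mode, the silyl enol ether adduct tert-butyl (2R,3S,4aS,5S,8aR)-3-(benzyloxy)-5-[(5R)-5-[(tert-butyldimethylsilyl)oxy]octyl]-2-methyl-4-oxo-7-[(triethylsilyl)oxy]-3,4,4a,5,8,8a-hexahydroquinoline-1(2H)-carboxylate F3. Buffered hydrolysis (AcOH/THF/H2O) should give the 4,7-diketone tert-butyl (2R,3S,4aS,5S,8aR)-3-(benzyloxy)-5-[(5R)-5-[(tert-butyldimethylsilyl)oxy]octyl]-2-methyl-4,7-dioxooctahydroquinoline-1(2H)-carboxylate F4. NaBH4 reduction should give the corresponding 4,7-diol (carbinol epimers) F5, and 1,1'-thiocarbonyldiimidazole the 4,7-bis(imidazol-1-ylcarbonothioyl) ester F6. Bu3SnH/AIBN should then give tert-butyl (2R,3R,4aS,5S,8aR)-3-(benzyloxy)-5-[(5R)-5-[(tert-butyldimethylsilyl)oxy]octyl]-2-methyloctahydroquinoline-1(2H)-carboxylate F7, which hydrogenolysis (H2, Pd/C, EtOAc) converts into 18.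

Step 5. Under the basic cyclisation conditions, configuration may be lost at C3 (enolisation of the α-benzyloxy ketone) or at C2 (reversible ring opening by β-elimination of the amine). The fallback avoids both deprotection and base; it sets out from 5 and returns at 8. The intact N-Boc ynone is cyclised by π-acid catalysis (Ph3PAuNTf2, 5 mol%, CH2Cl2, rt), a 6-endo-dig hydroamination by the carbamate nitrogen, which should give 8 directly under neutral conditions and also makes step 6 unnecessary.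

Step 13. The C4 carbinol is flanked by the C3 benzyloxy group and the ring fusion, so thioacylation may stay incomplete, and forcing it may cause syn-elimination of the thiocarbonate. The fallback replaces the radical deoxygenation by a Mozingo reduction; it sets out from 14 and returns at 18. Ketone 14 is converted with ethane-1,2-dithiol and Zn(OTf)2 (CH2Cl2, rt) into the C4 spiro-1,3-dithiolane of 14 F8. Raney nickel (W-2 grade, H2, EtOH, reflux) should then desulfurise C4, saturate C6=C7 and hydrogenolyse the benzyl ether in one operation, giving 18.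

Further compounds
F1 | step 11 | (3E,9R)-9-[(tert-butyldimethylsilyl)oxy]dodec-3-en-2-one | CCC[C@@H](O[Si](C)(C)C(C)(C)C)CCCC/C=C/C(C)=O
F2 | step 11 | triethyl{[(3E,9R)-9-[(tert-butyldimethylsilyl)oxy]dodeca-1,3-dien-2-yl]oxy}silane | CCC[C@@H](O[Si](C)(C)C(C)(C)C)CCCC/C=C/C(=C)O[Si](CC)(CC)CC
F3 | step 11 | tert-butyl (2R,3S,4aS,5S,8aR)-3-(benzyloxy)-5-[(5R)-5-[(tert-butyldimethylsilyl)oxy]octyl]-2-methyl-4-oxo-7-[(triethylsilyl)oxy]-3,4,4a,5,8,8a-hexahydroquinoline-1(2H)-carboxylate | c1ccccc1CO[C@@H]1C(=O)[C@H]2[C@@H](CCCC[C@H](O[Si](C)(C)C(C)(C)C)CCC)C=C(O[Si](CC)(CC)CC)C[C@H]2N(C(=O)OC(C)(C)C)[C@@H]1C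
F4 | step 11 | tert-butyl (2R,3S,4aS,5S,8aR)-3-(benzyloxy)-5-[(5R)-5-[(tert-butyldimethylsilyl)oxy]octyl]-2-methyl-4,7-dioxooctahydroquinoline-1(2H)-carboxylate | c1ccccc1CO[C@@H]1C(=O)[C@H]2[C@@H](CCCC[C@H](O[Si](C)(C)C(C)(C)C)CCC)CC(=O)C[C@H]2N(C(=O)OC(C)(C)C)[C@@H]1C
F5 | step 11 | 4,7-diol corresponding to F4 (C4 and C7 carbinol epimers) | c1ccccc1CO[C@@H]1C(O)[C@H]2[C@@H](CCCC[C@H](O[Si](C)(C)C(C)(C)C)CCC)CC(O)C[C@H]2N(C(=O)OC(C)(C)C)[C@@H]1C
F6 | step 11 | 4,7-bis[(1H-imidazol-1-ylcarbonothioyl)oxy] derivative of F5 | c1ccccc1CO[C@@H]1C(OC(=S)n3ccnc3)[C@H]2[C@@H](CCCC[C@H](O[Si](C)(C)C(C)(C)C)CCC)CC(OC(=S)n3ccnc3)C[C@H]2N(C(=O)OC(C)(C)C)[C@@H]1C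
F7 | step 11 | tert-butyl (2R,3R,4aS,5S,8aR)-3-(benzyloxy)-5-[(5R)-5-[(tert-butyldimethylsilyl)oxy]octyl]-2-methyloctahydroquinoline-1(2H)-carboxylate | c1ccccc1CO[C@@H]1C[C@H]2[C@@H](CCCC[C@H](O[Si](C)(C)C(C)(C)C)CCC)CCC[C@H]2N(C(=O)OC(C)(C)C)[C@@H]1C
F0 | step 5 | none | none
F8 | step 13 | C4 spiro-1,3-dithiolane of 14 | c1ccccc1CO[C@@H]1C2(SCCS2)[C@H]2[C@@H](CCCC[C@H](O[Si](C)(C)C(C)(C)C)CCC)C=CC[C@H]2N(C(=O)OC(C)(C)C)[C@@H]1C
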